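If the charge steered the substrate decay, the spring and dawn runs would part well clear of their scatter, and you could not carry a curve from them to a leaner flask.

| flask | substrate | first nucleophile | second nucleophile | remark | time |
|---|---|---|---|---|---|
| spring | 14 mM | 1 equiv | 4 equiv (fed, over 40 s) | run made earlier |  |
| dawn | 22 mM | 1 equiv | 4 equiv (fed, over 40 s) | run made earlier |  |
| flask | 10 mM | 1.00 equiv | 4.00 equiv (fed, over 40 s) |  | 10 min |

| run | time / min | substrate / % | target / % |
|---|---|---|---|
| spring | 0.667 | 78.6 | 11.7 |
| spring | 1.33 | 63.7 | 17.4 |
| spring | 2.50 | 46.0 | 26.1 |
| spring | 4.00 | 30.6 | 33.2 |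
| spring | 8.00 | 14.3 | 43.5 |
| dawn | 0.667 | 77.4 | 10.1 |
| dawn | 2.00 | 50.5 | 23.2 |
| dawn | 4.00 | 29.8 | 32.2 |
| dawn | 6.00 | 19.2 | 38.5 |
| dawn | 8.00 | 13.1 | 42.3 |

(standard deviation of a reading: 0.5 percentage points)

- in percentages every species weighs as the substrate in it: one idle adduct counts as two
- for target the idle adduct is counted in
- on the list of suspects stand: substrate + target <-> idle adduct; second nucleophile + intermediate -> other capture product; first nucleophile + intermediate -> target; substrate -> intermediate
- in an amount of target, one idle adduct counts as one target

1. amount of substrate in percent of the substrate charged, at 2.0 min, 5.0 min and 10 min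

At 8.00 min the two runs part by 1.2 percentage points. A difference of two readings scatters by 0.71 points. So you may carry the curve, with a small correction for the charge.

Between 4.00 min and 8.00 min the spring substrate falls at 0.190 min⁻¹. That number, the logarithm of the fall between two late readings over the time between them, is the tail constant, an apparent first-order rate constant. Test it on the dawn run. Its reading at 6.00 min, carried forward, gives 13.1% at 8.00 min, and the dawn reading there is 13.1%.

Now my own reckoning for the new flask. Carrying the spring reading at 8.00 min on to 10 min gives 9.78%. That first answer still belongs to the spring charge. Go round once more. The new flask has c(substrate) lower by 4.00 mM, and the gap between the runs, scaled to that step, lifts the reading by 0.6 points. Carried forward, that gives 10.2%.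

The forecast reads 53.5%, 25.3% and 10.6%, on the ground that the decay “barely depends on concentration”. Its last point stands 0.40 points above mine.

The flask gives 53.5%, 25.8% and 10.2%, and the forecast holds.

    substrate + target ⇌ idle adduct, settled at all times (K = 170 L mol⁻¹)
    second nucleophile + intermediate → other capture product (k = 41.9 L mol⁻¹ s⁻¹)
    first nucleophile + intermediate → target (k = 257 L mol⁻¹ s⁻¹)
    substrate → intermediate (k = 0.00405 s⁻¹)

Carry this flask's value at 5.0 min forward with the tail constant and you get 9.98% at 10 min, against 10.2%. The substrate left in this flask at 10 min is there mainly because the reading falls at that hour. A later hour would undo the forecast's 10.6%: this flask read at 100 min holds 0% of the substrate charged, 10 points lower.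

All runs were generated by integration with constants of no real substance.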